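Eudesmane numbering is used for the decalin: ring A = C1–C5 and C10, ring B = C5–C10; C4 carries the aryl ether, C10 the angular methyl, C7 the C11 side chain.
Retrosynthesis cuts, in order: the biaryl C–C bond, the aryl–allyl bond para to the ether oxygen, the aryl C–O bond of the tertiary ether, and last the two ring A bonds C1–C10 and C4–C5.
Forward: ring B is bought as (+)-dihydrocarvone. C10 and C5 are the α-carbon and the carbonyl carbon of its 2-methylcyclohexanone, and C1–C4 with the C4 methyl map onto ethyl vinyl ketone, so ring A is annulated in one Michael–aldol operation.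
The C4=C5 enone is reduced to the trans-decalin and taken through the enol triflate and the C3=C4 alkene to the 4α tertiary alcohol; this is O-arylated with a diaryliodonium salt, C11 is hydrated, and the arene is allylated and joined to the second aryl ring.
Stereochemistry: C7 from the chiral pool; C10 from a chiral-imine auxiliary in the annulation; C5 from axial protonation in the dissolving-metal reduction; C4 from epoxidation anti to the axial C10 methyl, the C4–O bond never being broken afterwards.

Key step: step 2

Remark: commercial (+)-dihydrocarvone is a mixture of C2 epimers; both converge because C2 is planar in the enamine that reacts in step 2, so 1 is drawn as the (2R,5R) isomer.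

Step 1
Reactants: 1 (+)-dihydrocarvone [(2R,5R)-2-methyl-5-(prop-1-en-2-yl)cyclohexan-1-one]; 2 (R)-1-phenylethylamine
Product: 3 (5R)-2-methyl-N-[(1R)-1-phenylethyl]-5-(prop-1-en-2-yl)cyclohexan-1-imine (C2 epimers)
Conditions: TsOH·H2O (cat.), toluene, reflux, Dean–Stark trap
Reagents that add atoms: none
Why: Acid-catalysed condensation of a ketone with a primary amine (imine formation) is driven by azeotropic removal of water; no stereocentre is set and C2 stays epimerisable.

Step 2
Reactants: 3 the imine; 4 ethyl vinyl ketone (pent-1-en-3-one)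
Product: 7 (+)-α-cyperone [(4aS,7R)-1,4a-dimethyl-7-(prop-1-en-2-yl)-4,4a,5,6,7,8-hexahydronaphthalen-2(3H)-one; eudesma-4,11-dien-3-one], via Michael adduct imine 5 (not isolated), via 1,5-diketone 6 (not isolated)
Conditions: 4 (1.3 equiv), THF, 40 °C; then 10% aq AcOH, rt; then KOH, MeOH, 60 °C (one flask)
Reagents that add atoms: none
Why: The imine reacts through its more substituted secondary enamine tautomer, which adds to the enone 4 in an aza-ene-like cyclic transition state with internal N–H transfer and so forms the C1–C10 bond at the methyl-bearing α-carbon; aqueous acid then frees the 1,5-diketone 6 and base condenses the α-carbon of its ethyl ketone (C4) with the ring carbonyl (C5). The closest known reaction type is the Robinson annulation in its chiral-imine (deracemising Michael) form. Ring A is closed in the aldol step by a 6-(enolexo)-exo-trig addition followed by E1cB loss of water to the conjugated C4=C5 enone. The one new stereocentre, quaternary C10, is set by the (R)-1-phenylethyl group on nitrogen, whose phenyl ring shields one enamine face so that 4 enters trans to the C7 isopropenyl group (10β-methyl), against the weak substrate preference for axial attack that would give the C10 epimer; C7 comes unchanged from 1. The step needs regioselectivity for C10 over C6, secured by exclusive reaction of the tetrasubstituted enamine tautomer, and facial selectivity at C10, secured by the auxiliary.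

Step 3
Reactants: 7 (+)-α-cyperone
Product: 9 5α-eudesma-3,11-dien-3-yl trifluoromethanesulfonate (trans-fused; 10β-CH3; 7β-isopropenyl; C3=C4 enol triflate), via lithium enolate 8 (not isolated)
Conditions: Li (2.2 equiv), t-BuOH (1.0 equiv), NH3(l)/THF, −78 °C; NH3 evaporated; PhNTf2 (1.5 equiv), THF, 0 °C → rt
Reagents that add atoms: N-phenylbis(trifluoromethanesulfonimide), O=S(=O)(N(c1ccccc1)S(=O)(=O)C(F)(F)F)C(F)(F)F
Why: Dissolving-metal (Birch-type) conjugate reduction protonates the β-carbanion at C5 axially on the α-face and should give the trans-fused decalin as its regiodefined C3–C4 lithium enolate, which is O-sulfonylated in the same flask (reductive enolate trapping); the isolated isopropenyl group is not reduced.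

Step 4
Reactants: 9 the enol triflate
Product: 10 (−)-α-selinene [(2R,4aR,8aR)-4a,8-dimethyl-2-(prop-1-en-2-yl)-1,2,3,4,4a,5,6,8a-octahydronaphthalene; eudesma-3,11-diene]
Conditions: Pd(OAc)2 (5 mol %), PPh3 (10 mol %), Bu3N, HCO2H, DMF, 60 °C
Reagents that add atoms: none
Why: Palladium-catalysed formate hydrogenolysis of an enol triflate (oxidative addition, decarboxylation of the formate ligand, C–H reductive elimination) removes the C3 oxygen and leaves the double bond fixed at C3=C4; no stereocentre is touched.

Step 5
Reactants: 10 α-selinene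
Product: 11 3α,4α-epoxyeudesm-11-ene (4β-CH3; 5α-H; 10β-CH3; 7β-isopropenyl)
Conditions: mCPBA (1.0 equiv), NaHCO3, CH2Cl2, −20 → 0 °C
Reagents that add atoms: 3-chloroperoxybenzoic acid, O=C(OO)c1cccc(Cl)c1
Why: Peracid (Prilezhaev) epoxidation should pick the more electron-rich trisubstituted ring alkene over the 1,1-disubstituted isopropenyl group and attack the α-face anti to the axial C10 methyl, which sets C4 (oxygen α, methyl β).

Step 6
Reactants: 11 the epoxide
Product: 12 selin-11-en-4α-ol [(1R,4aR,7R,8aR)-1,4a-dimethyl-7-(prop-1-en-2-yl)decahydronaphthalen-1-ol]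
Conditions: LiEt3BH (2.5 equiv), THF, 0 → 60 °C; then H2O
Reagents that add atoms: none
Why: Hydride opening of the trisubstituted epoxide by SN2 attack at the less substituted C3 leaves the C4–O bond intact, so the tertiary 4α-alcohol keeps the configuration set in step 5.

Step 7
Reactants: 13 4-bromo-2-chloro-1-iodobenzene; 14 1,3,5-trimethoxybenzene
Product: 16 (4-bromo-2-chlorophenyl)(2,4,6-trimethoxyphenyl)iodonium p-toluenesulfonate, via hydroxy(tosyloxy)iodoarene 15 (not isolated)
Conditions: mCPBA, TsOH·H2O, MeCN, 77 °C; then 14, rt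
Reagents that add atoms: p-toluenesulfonic acid monohydrate, Cc1ccc(S(=O)(=O)O)cc1.O
Why: One-pot diaryliodonium synthesis, in which the peracid oxidises the aryl iodide to the trivalent iodine species 15 and this arylates the electron-rich arene 14 by electrophilic aromatic substitution; no stereocentre is involved.

Step 8
Reactants: 12 selin-11-en-4α-ol; 16 the iodonium salt
Product: 18 4α-(4-bromo-2-chlorophenoxy)eudesm-11-ene (4β-CH3; 5α-H; 10β-CH3; 7β-isopropenyl), via sodium alkoxide 17 (not isolated)
Conditions: NaH (1.3 equiv), toluene, rt; then 16 (1.3 equiv), rt → 40 °C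
Reagents that add atoms: none
Why: Metal-free O-arylation of a tertiary alkoxide by a diaryliodonium salt (ligand exchange at trivalent iodine, then ligand coupling) should transfer the ortho-substituted, electron-poorer aryl group while the trimethoxyphenyl group stays on iodine; the C4–O bond is not broken, so C4 is retained.

Step 9
Reactants: 18 the aryl ether
Product: 19 4α-(4-bromo-2-chlorophenoxy)eudesman-11-ol
Conditions: Co(acac)2 (20 mol %), PhSiH3 (2.5 equiv), O2 (1 atm), THF/i-PrOH, rt
Reagents that add atoms: dioxygen, O=O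
Why: Mukaiyama hydration (hydrogen atom transfer from a cobalt hydride to the only alkene, capture of the tertiary C11 radical by O2, reduction) should give the Markovnikov tertiary alcohol; the aryl halides and the ether are inert and no stereocentre forms.

Step 10
Reactants: 19 the bromo chloro aryl ether
Product: 20 4α-(4-allyl-2-chlorophenoxy)eudesman-11-ol
Conditions: allylSnBu3 (1.5 equiv), Pd(PPh3)4 (5 mol %), toluene, 100 °C
Reagents that add atoms: allyltributylstannane, C=CC[Sn](CCCC)(CCCC)CCCC
Why: Stille coupling, in which zerovalent palladium inserts into the C–Br bond far faster than into the hindered C–Cl bond, should place the allyl group para to the ether oxygen under neutral conditions that do not move the double bond.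

Step 11
Reactants: 21 4-bromophenol
Product: 22 1-(allyloxy)-4-bromobenzene
Conditions: allyl bromide, K2CO3, acetone, reflux
Reagents that add atoms: allyl bromide, C=CCBr
Why: Williamson ether synthesis (SN2 of the phenoxide on allyl bromide).

Step 12
Reactants: 22 1-(allyloxy)-4-bromobenzene
Product: 23 2-allyl-4-bromophenol
Conditions: N,N-diethylaniline, 190 °C
Reagents that add atoms: none
Why: Aromatic Claisen rearrangement, a [3,3]-sigmatropic shift to the ortho position followed by tautomerisation; the two ortho positions are equivalent.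

Step 13
Reactants: 23 2-allyl-4-bromophenol
Product: 24 2-allyl-4-(4,4,5,5-tetramethyl-1,3,2-dioxaborolan-2-yl)phenol
Conditions: B2pin2, Pd(dppf)Cl2 (3 mol %), KOAc, dioxane, 85 °C
Reagents that add atoms: bis(pinacolato)diboron, CC1(C)OB(OC1(C)C)B1OC(C)(C)C(C)(C)O1
Why: Miyaura borylation of the aryl bromide under the weak base KOAc, which tolerates the free phenol and the allyl group.

Step 14
Reactants: 20 the allyl chloro aryl ether; 24 the arylboronate
Product: 25 CNP0219722.1 [4α-{[3',5-diallyl-4'-hydroxy-(1,1'-biphenyl)-2-yl]oxy}eudesman-11-ol; the honokiol 2-O-ether of cryptomeridiol at C4]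
Conditions: Pd(OAc)2 (5 mol %), SPhos (10 mol %), K3PO4, dioxane/H2O, 80 °C
Reagents that add atoms: none
Why: Suzuki–Miyaura coupling with an electron-rich dialkylbiarylphosphine ligand, which allows oxidative addition into the hindered ortho-alkoxy aryl chloride, joins the two aryl rings and should give the target directly because no protecting group is carried.

Compound list
1 | (+)-dihydrocarvone, (2R,5R)-2-methyl-5-(prop-1-en-2-yl)cyclohexan-1-one | C[C@@H]1CC[C@@H](C(C)=C)CC1=O | starting material
2 | (R)-1-phenylethylamine | C[C@@H](N)c1ccccc1 | starting material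
3 | (5R)-2-methyl-N-[(1R)-1-phenylethyl]-5-(prop-1-en-2-yl)cyclohexan-1-imine (C2 epimers) | CC1CC[C@@H](C(C)=C)CC1=N[C@H](C)c1ccccc1 | intermediate
4 | ethyl vinyl ketone (pent-1-en-3-one) | C=CC(=O)CC | starting material
5 | (2S,5R)-2-methyl-2-(3-oxopentyl)-N-[(1R)-1-phenylethyl]-5-(prop-1-en-2-yl)cyclohexan-1-imine | CCC(=O)CC[C@]1(C)CC[C@@H](C(C)=C)CC1=N[C@H](C)c1ccccc1 | intermediate
6 | (2S,5R)-2-methyl-2-(3-oxopentyl)-5-(prop-1-en-2-yl)cyclohexan-1-one | CCC(=O)CC[C@]1(C)CC[C@@H](C(C)=C)CC1=O | intermediate
7 | (+)-α-cyperone, (4aS,7R)-1,4a-dimethyl-7-(prop-1-en-2-yl)-4,4a,5,6,7,8-hexahydronaphthalen-2(3H)-one | O=C1CC[C@]3(C)CC[C@@H](C(C)=C)CC3=C1C | intermediate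
8 | lithium 5α-eudesma-3,11-dien-3-olate | [Li+].CC2=C([O-])CC[C@]3(C)CC[C@@H](C(C)=C)C[C@H]32 | intermediate
9 | 5α-eudesma-3,11-dien-3-yl trifluoromethanesulfonate | CC2=C(OS(=O)(=O)C(F)(F)F)CC[C@]3(C)CC[C@@H](C(C)=C)C[C@H]32 | intermediate
10 | (−)-α-selinene, eudesma-3,11-diene | CC2=CCC[C@]3(C)CC[C@@H](C(C)=C)C[C@H]32 | intermediate
11 | 3α,4α-epoxyeudesm-11-ene | O1[C@]2(C)[C@H]1CC[C@]3(C)CC[C@@H](C(C)=C)C[C@H]32 | intermediate
12 | selin-11-en-4α-ol, (1R,4aR,7R,8aR)-1,4a-dimethyl-7-(prop-1-en-2-yl)decahydronaphthalen-1-ol | O[C@]2(C)CCC[C@]3(C)CC[C@@H](C(C)=C)C[C@H]32 | intermediate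
13 | 4-bromo-2-chloro-1-iodobenzene | Clc1cc(Br)ccc1I | starting material
14 | 1,3,5-trimethoxybenzene | COc1cc(OC)cc(OC)c1 | starting material
15 | 4-bromo-2-chloro-1-[hydroxy(tosyloxy)iodo]benzene | OI(OS(=O)(=O)c1ccc(C)cc1)c1ccc(Br)cc1Cl | intermediate
16 | (4-bromo-2-chlorophenyl)(2,4,6-trimethoxyphenyl)iodonium p-toluenesulfonate | COc1cc(OC)c([I+]c2ccc(Br)cc2Cl)c(OC)c1.Cc1ccc(S(=O)(=O)[O-])cc1 | intermediate
17 | sodium alkoxide of selin-11-en-4α-ol | [Na+].[O-][C@]2(C)CCC[C@]3(C)CC[C@@H](C(C)=C)C[C@H]32 | intermediate
18 | 4α-(4-bromo-2-chlorophenoxy)eudesm-11-ene | Clc1cc(Br)ccc1O[C@]2(C)CCC[C@]3(C)CC[C@@H](C(C)=C)C[C@H]32 | intermediate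
19 | 4α-(4-bromo-2-chlorophenoxy)eudesman-11-ol | Clc1cc(Br)ccc1O[C@]2(C)CCC[C@]3(C)CC[C@@H](C(C)(C)O)C[C@H]32 | intermediate
20 | 4α-(4-allyl-2-chlorophenoxy)eudesman-11-ol | C=CCc1ccc(O[C@]2(C)CCC[C@]3(C)CC[C@@H](C(C)(C)O)C[C@H]32)c(Cl)c1 | intermediate
21 | 4-bromophenol | Oc1ccc(Br)cc1 | starting material
22 | 1-(allyloxy)-4-bromobenzene | C=CCOc1ccc(Br)cc1 | intermediate
23 | 2-allyl-4-bromophenol | C=CCc1cc(Br)ccc1O | intermediate
24 | 2-allyl-4-(4,4,5,5-tetramethyl-1,3,2-dioxaborolan-2-yl)phenol | C=CCc1cc(B2OC(C)(C)C(C)(C)O2)ccc1O | intermediate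
25 | CNP0219722.1, 4α-{[3',5-diallyl-4'-hydroxy-(1,1'-biphenyl)-2-yl]oxy}eudesman-11-ol | C=CCc1ccc(O[C@]2(C)CCC[C@]3(C)CC[C@@H](C(C)(C)O)C[C@H]32)c(-c2ccc(O)c(CC=C)c2)c1 | target

Total step count: 14. Longest linear sequence: 10 steps (steps 1, 2, 3, 4, 5, 6, 8, 9, 10, 14).

Steps most likely to fail

Step 8. Ligand coupling at trivalent iodine may be slow for this very hindered tertiary alkoxide, so that base-induced aryne formation from the salt or simple recovery of the alcohol takes over. The fallback sets out from 12 and comes back at 18. The potassium alkoxide of 12 (KH, 18-crown-6, THF, 0 °C) would displace fluoride from 2-chloro-1-fluoro-4-nitrobenzene by SNAr para to the nitro group to give 4α-(2-chloro-4-nitrophenoxy)eudesm-11-ene F1. Reduction of the nitro group (Fe, NH4Cl, EtOH/H2O, 70 °C) would give 4α-(4-amino-2-chlorophenoxy)eudesm-11-ene F2. A non-aqueous Sandmeyer bromination (t-BuONO, CuBr2, MeCN, 0 °C → rt) would then give 18.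

Step 6. Hydride attack at C3 cannot follow the trans-diaxial opening path of this rigid epoxide, so the opening may stall or be diverted to base-induced isomerisation to an allylic alcohol. The fallback sets out from 7 and comes back at 12. The lithium enolate 8, made as in step 3, would be oxidised at C4 on the α-face with 2-(phenylsulfonyl)-3-phenyloxaziridine (THF, −78 °C) to 4α-hydroxy-5α-eudesm-11-en-3-one F3. Condensation with TsNHNH2 (EtOH, rt) would give the tosylhydrazone of that ketone F4. Reduction with catecholborane (CHCl3, 0 °C) and then NaOAc·3H2O at reflux would remove the C3 carbonyl and give 12.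

Step 14. Protodeboronation of the electron-rich hydroxyaryl boronate 24 may outrun the slow oxidative addition into the chloride flanked by the bulky tertiary alkoxy group, and long heating may shift the allyl double bonds into conjugation. The fallback sets out from 20 and comes back at 25, with the polarity of the coupling reversed. Borylation of 20 (Pd2(dba)3, XPhos, B2pin2, KOAc, dioxane, 100 °C) would give 4α-[4-allyl-2-(4,4,5,5-tetramethyl-1,3,2-dioxaborolan-2-yl)phenoxy]eudesman-11-ol F5. This would be coupled with the unhindered bromide 23 (Pd(dppf)Cl2, K2CO3, dioxane/H2O, 70 °C) to give 25.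

Further compounds
F1 | step 8 | 4α-(2-chloro-4-nitrophenoxy)eudesm-11-ene | Clc1cc([N+](=O)[O-])ccc1O[C@]2(C)CCC[C@]3(C)CC[C@@H](C(C)=C)C[C@H]32
F2 | step 8 | 4α-(4-amino-2-chlorophenoxy)eudesm-11-ene | Clc1cc(N)ccc1O[C@]2(C)CCC[C@]3(C)CC[C@@H](C(C)=C)C[C@H]32
F3 | step 6 | 4α-hydroxy-5α-eudesm-11-en-3-one | O[C@]2(C)C(=O)CC[C@]3(C)CC[C@@H](C(C)=C)C[C@H]32
F4 | step 6 | tosylhydrazone of 4α-hydroxy-5α-eudesm-11-en-3-one | O[C@]2(C)C(=NNS(=O)(=O)c1ccc(C)cc1)CC[C@]3(C)CC[C@@H](C(C)=C)C[C@H]32
F5 | step 14 | 4α-[4-allyl-2-(4,4,5,5-tetramethyl-1,3,2-dioxaborolan-2-yl)phenoxy]eudesman-11-ol | C=CCc1ccc(O[C@]2(C)CCC[C@]3(C)CC[C@@H](C(C)(C)O)C[C@H]32)c(B4OC(C)(C)C(C)(C)O4)c1
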